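## Analysis of the target

Compound 31 is a 2',4'-dihydroxy-6'-methoxychalcone whose ring A (the phloroglucinol-derived ring) is bonded at C3' to C4 of a 2,4,6-trisubstituted tetrahydropyran. In the pyran, O1 is flanked by C2, which carries a 2-(4-hydroxyphenyl)ethyl chain, and by C6, which carries a 4-hydroxyphenyl group; C3 and C5 are methylene groups. The three stereocentres are 2S, 4R and 6S. All three substituents are mutually cis, so they can all be equatorial on one chair, but the centres are related 1,3 and 1,5 across the ring and not by adjacency. The sensitive groups are the E-enone (reducible, and able to close onto the 2'-hydroxyl as a flavanone), four free phenols, the very electron-rich ring A, and the C6–O1 bond, a para-hydroxybenzylic ether that ionizes under acid. The synthesis is hard because the C4–aryl bond joins a secondary carbon to an aryl group with two ortho oxygens, and because the acyl group must enter ring A at one defined position. The protecting groups must also survive a strong Lewis acid at one stage and an organolithium at another, and still leave without hydrogenation or harsh acid once the chalcone exists. The strategy rests on two features. C4 lies between C3H2 and C5H2, which lead to the two oxygen-bearing carbons C2 and C6, so the pyran is the reduced, cyclized form of a 1,5-diketone whose only stereocentre is C4. Ring A, before acylation, is symmetric about its C1'–C4' axis, so its two free positions are equivalent.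

## Retrosynthetic reasoning

31 to 30, then 25 and 28. The last operation is release of five acetal-protected phenols from 30. The enone of 30 is cut between ring A and the carbonyl carbon: aryllithium 29, made from bromide 25, acylates amide 28, which brings the complete E-enone with it. This cut avoids a Friedel–Crafts acylation on a substrate carrying an acid-labile benzylic ether. Amide 28 is traced through 27 to 26 by olefination and phenol protection.

25 to 24, 23 and 22. Bromide 25 comes from 24 by electrophilic bromination, which has to choose ring A over two mono-oxygenated rings; the two free positions of ring A in 24 interconvert by rotation about the C4–aryl bond, so only one monobromide exists. Ether 24 comes from tetraphenol 23, and 23 from tetrabenzyl ether 22 by hydrogenolysis. The exchange of protecting groups is needed because benzyl ethers are the ones that survive the ring-forming step but cannot be removed once the enone is present. Acetal ethers tolerate the organolithium and leave under mild acid.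

22 to 20. Both ring C–O bonds are opened and C2 and C6 are raised to the ketone level, which gives the open-chain 1,5-diketone 20 with the future C4 as its single stereocentre. In the forward direction the ring oxygen is one of the two carbonyl oxygens, so one C–O bond (O1–C2) is new, the other (O1–C6) is the reduced carbonyl bond, and two C–H bonds are made. The cut is placed here because the ring and both oxygen-bearing stereocentres then follow from C4 in one operation. The forward reaction must deliver hydride twice, each time axially to a cyclic oxocarbenium ion.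

20 to 15 and 18. The bond between the alkyl ketone carbonyl and the arylethyl CH2 is cut. Thioester 15 couples with organozinc 19, made from iodide 18, which comes from 16 through 17. A palladium-catalysed acyl coupling is chosen because it leaves the aryl ketone untouched.

15 to 14, then 11 and 12. The aryl ketone is cut between the carbonyl and its aryl ring: Grignard reagent 13, from bromide 12, adds once to the N-methoxy-N-methylamide arm of 11 while the other arm is masked as a carboxylate. Acid 14 is then activated as thioester 15.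

11 to 10 and 9. The two arms of 11 are told apart by opening the achiral anhydride 9 enantioselectively to half-ester 10. This is the only point where an external chiral influence acts, and it acts at carbonyl groups remote from the bulky aryl group. Either enantiomer of the half-ester could be carried on by exchanging the roles of the two arms, so the route does not depend on one sense of induction.

9 to 8 and 6. The bonds C3–C4 and C4–C5 of the future pyran are cut: the aldehyde carbon of 6 receives two acetic acid arms through bis-adduct 7, which gives diacid 8 and then anhydride 9. The hindered C4–aryl connection is thereby built by carbonyl chemistry at the very start.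

6 to 5, 4, 2 and 1. The formyl–aryl bond is cut: directed metalation of 2 between its two acetal ethers gives aryllithium 3 and then aldehyde 4. Benzyl ethers cannot serve at this stage (alkyllithiums deprotonate their benzylic carbon), and acetal ethers cannot pass the silyl triflate of the key step. The groups are therefore exchanged at the aldehyde, through 5 to 6. Ether 2 comes from 1.

## Alternatives that were turned down

Alternative 1: C3–C4 and C4–C5 are cut and C4 is treated as an acyl-anion equivalent. In the forward key step the lithio derivative of 2-(tert-butyldimethylsilyl)-1,3-dithiane A2 opens epoxide A3 at its CH2 carbon. A polar additive then triggers a 1,4-Brook shift of silicon to the new alkoxide, and the regenerated carbanion opens aryl epoxide A4, again at CH2, to give A1 with the whole C2–C6 chain in one flask.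
- For it: C2 and C6 come from two enantiopure epoxides by SN2 openings, so their absolute configuration is more secure than in the chosen route, where both are relayed from C4. The coupling is also convergent.
- Against it: C4 arrives as a masked ketone without ring A. After ring closure and removal of the dithioacetal, a di-ortho-oxygenated aryl metal must add to a ring ketone, and the tertiary benzylic hydroxyl must then be removed with control of C4. The para-alkoxy aryl epoxide A4 is prone to benzylic opening. The ring closure at C6 has to be engineered, and thioacetal cleavage in the presence of electron-rich arenes is delicate.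
- Comparison: the chosen route has ring A on the future C4 from aldehyde 6 onward and needs one chiral catalyst instead of two enantiopure building blocks. It should reach 22 in fewer operations after the stereocentres are in place.

Alternative 2: C2–C3 is cut. Dioxanone A6 is converted into its silyl ketene acetal with a lithium amide base and a chlorosilane, and the Ireland–Claisen rearrangement through a boat transition state contracts it to dihydropyran acid A5. This closes the ring, places the carboxyl at C2 cis to the C6 aryl group, and leaves ring A on a C4=C5 alkene.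
- For it: the 2,6-cis relation comes from pericyclic chirality transfer, which is at least as reliable as the hydride deliveries of the chosen route, and ring A is present from the start.
- Against it: C4 must still be set by hydrogenating a trisubstituted alkene bearing a di-ortho-substituted aryl group, which is slow and exposes the allylic and benzylic C6–O1 bond to hydrogenolysis. The C2 carboxyl must be turned into the arylethyl chain by reduction, olefination and hydrogenation. A6 requires an enantiopure diol that already carries the hindered 1-arylvinyl unit.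
- Comparison: the chosen route sets C4 first, by a desymmetrization far from the hindered aryl group, and introduces the C2 side chain complete. Alternative 2 would add three or four steps after the ring is formed.

Alternative 3: C5–C6 and O1–C2 are cut. Siloxydiene A8 and aldehyde A9 combine in a hetero-Diels–Alder reaction under the chiral Schiff-base CrCl complex A10 (trivalent chromium; drawn with the (1S,2R)-amino alcohol, the antipode being equally accessible) to give A7. The ring and both cis stereocentres at C2 and C6 are formed in one catalytic step.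
- For it: it is the most convergent of the four plans and the only one that sets two stereocentres catalytically in one step. Up to the ring it is shorter than the chosen route.
- Against it: C4 emerges as an enol silane, so the bond from C4 to the di-ortho-oxygenated ring A must be made late, either by cross-coupling of a hindered aryl metal or by addition to the ring ketone. A face-selective reduction must then set C4 next to a benzylic ether. The aldehyde needs an electron-poor acyl protecting group to react, which adds protecting-group changes.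
- Comparison: the chosen route makes its most hindered bond first and by simple carbonyl chemistry, and it leaves the ring closure as the single demanding step.

Key step: step 14

Assumption: the quinine-derived catalyst of step 7 is taken to deliver the (R)-half-ester 10; should the sense be the opposite, the quinidine-derived pseudo-enantiomer is used and nothing else changes.

## Route

Step 1
Reactants: 1 5-methoxyresorcinol
Product: 2 1-methoxy-3,5-bis(methoxymethoxy)benzene
Conditions: MOMCl (2.5 equiv), i-Pr2NEt (3 equiv), CH2Cl2, 0 °C to rt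
Reagents that add atoms: chloromethyl methyl ether, COCCl
Why: Williamson-type O-alkylation of both phenols; the methoxymethyl ethers are chosen because they are strong ortho-directing groups for the metalation of step 2.

Step 2
Reactants: 2 1-methoxy-3,5-bis(methoxymethoxy)benzene
Product: 4 4-methoxy-2,6-bis(methoxymethoxy)benzaldehyde, via 4-methoxy-2,6-bis(methoxymethoxy)phenyllithium 3 (not isolated)
Conditions: n-BuLi (1.1 equiv), TMEDA, THF, 0 °C; then DMF, 0 °C to rt; aq NH4Cl
Reagents that add atoms: N,N-dimethylformamide, CN(C)C=O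
Why: Directed ortho-metalation; the position between the two acetal ethers is deprotonated preferentially because both chelate lithium and the methyl ether is the weaker director, and aryllithium 3 is formylated by the formamide.

Step 3
Reactants: 4 4-methoxy-2,6-bis(methoxymethoxy)benzaldehyde
Product: 5 2,6-dihydroxy-4-methoxybenzaldehyde
Conditions: 3 M HCl, MeOH, 50 °C
Reagents that add atoms: none
Why: Acid-catalysed acetal exchange removes both methoxymethyl groups, which would not survive the silyl triflate of step 14; the hydrogen-bonded dihydroxy aldehyde is stable to these conditions.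

Step 4
Reactants: 5 2,6-dihydroxy-4-methoxybenzaldehyde
Product: 6 2,6-bis(benzyloxy)-4-methoxybenzaldehyde
Conditions: BnBr (2.5 equiv), K2CO3 (3 equiv), DMF, 65 °C
Reagents that add atoms: benzyl bromide, BrCc1ccccc1
Why: Williamson etherification of both chelated phenols under standard forcing conditions; benzyl ethers tolerate hot alkali, organomagnesium and organozinc reagents and the Lewis acid of the key step.

Step 5
Reactants: 6 2,6-bis(benzyloxy)-4-methoxybenzaldehyde
Product: 8 3-[2,6-bis(benzyloxy)-4-methoxyphenyl]pentanedioic acid, via diethyl 2,4-diacetyl-3-[2,6-bis(benzyloxy)-4-methoxyphenyl]pentanedioate 7 (not isolated)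
Conditions: ethyl acetoacetate (2.2 equiv), piperidine (0.2 equiv), EtOH, rt to 50 °C; then 10 M NaOH, EtOH, reflux; HCl to pH 2
Reagents that add atoms: ethyl acetoacetate, CCOC(=O)CC(C)=O; sodium hydroxide, [Na+].[OH-]
Why: Knoevenagel condensation followed by Michael addition of a second acetoacetate gives bis-adduct 7; concentrated alkali then removes both acetyl groups by retro-Claisen cleavage and saponifies the esters. The carbon that becomes C4 is still prochiral.

Step 6
Reactants: 8 3-[2,6-bis(benzyloxy)-4-methoxyphenyl]pentanedioic acid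
Product: 9 4-[2,6-bis(benzyloxy)-4-methoxyphenyl]oxane-2,6-dione
Conditions: Ac2O, 100 °C; evaporate, crystallize
Reagents that add atoms: none
Why: Cyclodehydration of a glutaric acid to its six-membered anhydride; the product is achiral and has two enantiotopic carbonyl groups.

Step 7
Reactants: 9 4-[2,6-bis(benzyloxy)-4-methoxyphenyl]oxane-2,6-dione
Product: 10 (3R)-3-[2,6-bis(benzyloxy)-4-methoxyphenyl]-5-methoxy-5-oxopentanoic acid
Conditions: MeOH (10 equiv), 9-amino-9-deoxy-epi-quinine 3,5-bis(trifluoromethyl)benzenesulfonamide (10 mol %), MTBE, rt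
Reagents that add atoms: methanol, CO
Why: Organocatalytic enantioselective alcoholysis (desymmetrization) of a prochiral cyclic anhydride: the quinuclidine nitrogen activates methanol as a general base while the sulfonamide N–H binds one of the two enantiotopic carbonyl groups, so the stereocentre (the later C4) is set as R by catalyst control. The reacting carbonyls are remote from the bulky aryl group, and the half-ester can be recrystallized to raise its enantiomeric purity.

Step 8
Reactants: 10 (3R)-3-[2,6-bis(benzyloxy)-4-methoxyphenyl]-5-methoxy-5-oxopentanoic acid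
Product: 11 (3S)-3-[2,6-bis(benzyloxy)-4-methoxyphenyl]-5-[methoxy(methyl)amino]-5-oxopentanoic acid
Conditions: MeNHOMe·HCl (2 equiv), i-PrMgCl (5 equiv), THF, −20 to 0 °C; 1 M HCl
Reagents that add atoms: N,O-dimethylhydroxylamine hydrochloride, CNOC.Cl
Why: Aminolysis of the methyl ester by the chloromagnesium amide (Weinreb amide synthesis) while the acid arm is masked in the flask as its magnesium carboxylate, so the two arms stay differentiated. The stereocentre is not touched; its descriptor changes only through the priority rules.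

Step 9
Reactants: 11 (3S)-3-[2,6-bis(benzyloxy)-4-methoxyphenyl]-5-[methoxy(methyl)amino]-5-oxopentanoic acid; 12 1-(benzyloxy)-4-bromobenzene
Product: 14 (3S)-3-[2,6-bis(benzyloxy)-4-methoxyphenyl]-5-[4-(benzyloxy)phenyl]-5-oxopentanoic acid, via 4-(benzyloxy)phenylmagnesium bromide 13 (not isolated)
Conditions: 12, Mg, THF, reflux; separately 11, i-PrMgCl (1.0 equiv), THF, −20 °C; then 13 (1.5 equiv), −20 to 0 °C; 1 M HCl
Reagents that add atoms: none
Why: Weinreb ketone synthesis; Grignard reagent 13 adds once to the amide, the chelated tetrahedral intermediate collapses only on acidic work-up, and the magnesium carboxylate is inert.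

Step 10
Reactants: 14 (3S)-3-[2,6-bis(benzyloxy)-4-methoxyphenyl]-5-[4-(benzyloxy)phenyl]-5-oxopentanoic acid
Product: 15 S-ethyl (3S)-3-[2,6-bis(benzyloxy)-4-methoxyphenyl]-5-[4-(benzyloxy)phenyl]-5-oxopentanethioate
Conditions: EtSH (3 equiv), EDC·HCl (1.3 equiv), DMAP (0.1 equiv), CH2Cl2, 0 °C to rt
Reagents that add atoms: ethanethiol, CCS
Why: Carbodiimide and DMAP mediated (Steglich) thioesterification; the thioester is the acyl donor for a ketone synthesis that tolerates the aryl ketone already present.

Step 11
Reactants: 16 tyrosol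
Product: 17 2-[4-(benzyloxy)phenyl]ethanol
Conditions: BnBr (1.05 equiv), K2CO3, acetone, reflux
Reagents that add atoms: benzyl bromide, BrCc1ccccc1
Why: Williamson etherification; carbonate deprotonates only the phenol, so the primary alcohol stays free.

Step 12
Reactants: 17 2-[4-(benzyloxy)phenyl]ethanol
Product: 18 1-(benzyloxy)-4-(2-iodoethyl)benzene
Conditions: I2, PPh3, imidazole, CH2Cl2, 0 °C to rt
Reagents that add atoms: iodine, [I][I]
Why: Appel-type iodination of a primary alcohol through its alkoxyphosphonium salt; it gives the iodide needed for zinc insertion.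

Step 13
Reactants: 15 S-ethyl (3S)-3-[2,6-bis(benzyloxy)-4-methoxyphenyl]-5-[4-(benzyloxy)phenyl]-5-oxopentanethioate; 18 1-(benzyloxy)-4-(2-iodoethyl)benzene
Product: 20 (3R)-3-[2,6-bis(benzyloxy)-4-methoxyphenyl]-1,7-bis[4-(benzyloxy)phenyl]heptane-1,5-dione, via 2-[4-(benzyloxy)phenyl]ethylzinc iodide 19 (not isolated)
Conditions: 18, Zn dust (activated with BrCH2CH2Br and Me3SiCl), LiCl, THF, 40 °C; then 15, PdCl2(PPh3)2 (5 mol %), toluene, rt
Reagents that add atoms: none
Why: Fukuyama coupling: zerovalent palladium formed in the flask inserts into the C–S bond, alkylzinc iodide 19 transmetalates and reductive elimination gives the ketone. Organozinc reagents do not add to the aryl ketone or to the product, and the stereocentre is not enolizable, so its configuration is kept (descriptor R by the priority rules).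

Step 14
Reactants: 20 (3R)-3-[2,6-bis(benzyloxy)-4-methoxyphenyl]-1,7-bis[4-(benzyloxy)phenyl]heptane-1,5-dione
Product: 22 (2S,4R,6S)-4-[2,6-bis(benzyloxy)-4-methoxyphenyl]-2-{2-[4-(benzyloxy)phenyl]ethyl}-6-[4-(benzyloxy)phenyl]oxane, via 2-(triethylsilyloxy)oxane 21 (not isolated)
Conditions: Et3SiH (6 equiv), Me3SiOTf (0.3 equiv), CH2Cl2, −78 to −30 °C; Et3N then aq NaHCO3 at −30 °C
Reagents that add atoms: none
Why: The silyl triflate activates the more electrophilic dialkyl ketone, and the oxygen of the aryl ketone, made nucleophilic by the para benzyloxy group, adds to it in a 6-exo-trig closure that forms the one new skeletal bond O1–C2 and gives a cyclic, aryl-stabilized oxocarbenium ion at C6 with C2 as a silyl ketal. Et3SiH reduces this ion to 21, the ketal then ionizes to a second oxocarbenium ion at C2 that is reduced in turn, and the oxygen of the former alkyl ketone leaves as hexaethyldisiloxane, so the ring oxygen is the old aryl-ketone oxygen and the O1–C6 bond is the reduced carbonyl bond. The closest known reaction type is the reductive etherification of 1,5-diketones and of δ-hydroxy or δ-silyloxy ketones with Et3SiH and a silyl triflate to cis-2,6-disubstituted tetrahydropyrans, para-alkoxyaryl ketones included. Each ion is a half-chair in which the bulky ring A group at C4 is pseudo-equatorial, and hydride enters axially through a chair-like transition state. C6 is therefore set as S by C4 (aryl group equatorial, cis to ring A), and C2 is set as S by C4 and C6 together (side chain equatorial), which gives the all-cis ring. The step needs ring closure to precede any hydride transfer, which the fast intramolecular capture of the activated ketone, set against slow bimolecular transfer from a weak hydride donor, should secure. It also needs the ions not to be trapped by ring A, which the benzyl ethers on its two ortho oxygens ensure, and the benzylic C6–O1 bond not to be reduced further, which the low temperature and the cold basic quench ensure. Excess silane keeps every cation short-lived, so that no 4H-pyran is oxidized to a pyrylium ion and C4, which has no acidic hydrogen, keeps its configuration.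

Step 15
Reactants: 22 (2S,4R,6S)-4-[2,6-bis(benzyloxy)-4-methoxyphenyl]-2-{2-[4-(benzyloxy)phenyl]ethyl}-6-[4-(benzyloxy)phenyl]oxane
Product: 23 2-[(2S,4R,6S)-2-[2-(4-hydroxyphenyl)ethyl]-6-(4-hydroxyphenyl)oxan-4-yl]-5-methoxybenzene-1,3-diol
Conditions: H2 (1 atm), 10% Pd/C, EtOAc/MeOH, rt; stopped after four equivalents are taken up
Reagents that add atoms: none
Why: Hydrogenolysis of four aryl benzyl ethers, which cleave far faster than the secondary cyclic benzylic ether C6–O1. It is done before the enone exists because the chalcone alkene would be hydrogenated.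

Step 16
Reactants: 23 2-[(2S,4R,6S)-2-[2-(4-hydroxyphenyl)ethyl]-6-(4-hydroxyphenyl)oxan-4-yl]-5-methoxybenzene-1,3-diol
Product: 24 (2S,4R,6S)-4-[4-methoxy-2,6-bis(methoxymethoxy)phenyl]-2-{2-[4-(methoxymethoxy)phenyl]ethyl}-6-[4-(methoxymethoxy)phenyl]oxane
Conditions: NaH (6 equiv), MOMCl (6 equiv), DMF, 0 °C to rt
Reagents that add atoms: chloromethyl methyl ether, COCCl
Why: Williamson-type O-alkylation of all four phenoxides; the acetal ethers tolerate the bromination and the organolithium that follow and leave at the end under mild acid.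

Step 17
Reactants: 24 (2S,4R,6S)-4-[4-methoxy-2,6-bis(methoxymethoxy)phenyl]-2-{2-[4-(methoxymethoxy)phenyl]ethyl}-6-[4-(methoxymethoxy)phenyl]oxane
Product: 25 (2S,4R,6S)-4-[3-bromo-4-methoxy-2,6-bis(methoxymethoxy)phenyl]-2-{2-[4-(methoxymethoxy)phenyl]ethyl}-6-[4-(methoxymethoxy)phenyl]oxane
Conditions: NBS (1.0 equiv), MeCN, −20 to 0 °C, dark
Reagents that add atoms: N-bromosuccinimide, O=C1CCC(=O)N1Br
Why: Electrophilic aromatic bromination; ring A, with three oxygen donors, is far more nucleophilic than the two mono-oxygenated rings. Its two free positions interconvert by rotation about the C4–aryl bond, so one equivalent should give a single monobromide.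

Step 18
Reactants: 26 4-hydroxybenzaldehyde
Product: 27 4-(methoxymethoxy)benzaldehyde
Conditions: MOMCl (1.3 equiv), i-Pr2NEt (1.5 equiv), CH2Cl2, 0 °C to rt
Reagents that add atoms: chloromethyl methyl ether, COCCl
Why: Williamson-type O-alkylation of the phenol, which gives the same protecting group as on the pyran fragment.

Step 19
Reactants: 27 4-(methoxymethoxy)benzaldehyde
Product: 28 (2E)-N-methoxy-3-[4-(methoxymethoxy)phenyl]-N-methylprop-2-enamide
Conditions: (EtO)2P(O)CH2C(O)N(OMe)Me (1.2 equiv), NaH, THF, 0 °C to rt
Reagents that add atoms: diethyl [2-[methoxy(methyl)amino]-2-oxoethyl]phosphonate, CCOP(=O)(CC(=O)N(C)OC)OCC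
Why: Horner–Wadsworth–Emmons olefination with a stabilized phosphonate anion, which gives the E-alkene.

Step 20
Reactants: 25 (2S,4R,6S)-4-[3-bromo-4-methoxy-2,6-bis(methoxymethoxy)phenyl]-2-{2-[4-(methoxymethoxy)phenyl]ethyl}-6-[4-(methoxymethoxy)phenyl]oxane; 28 (2E)-N-methoxy-3-[4-(methoxymethoxy)phenyl]-N-methylprop-2-enamide
Product: 30 (2E)-1-{6-methoxy-2,4-bis(methoxymethoxy)-3-[(2S,4R,6S)-2-{2-[4-(methoxymethoxy)phenyl]ethyl}-6-[4-(methoxymethoxy)phenyl]oxan-4-yl]phenyl}-3-[4-(methoxymethoxy)phenyl]prop-2-en-1-one, via ring A aryllithium 29 (not isolated)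
Conditions: n-BuLi (1.05 equiv), THF, −78 °C, 15 min; then 28 (1.3 equiv), −78 to −20 °C; aq NH4Cl
Reagents that add atoms: none
Why: Bromine–lithium exchange, which at −78 °C is faster than deprotonation at C6–H or next to the acetal ethers, gives 29; this adds to the carbonyl of the Weinreb amide, whose chelated tetrahedral intermediate prevents a second addition. The E-alkene is carried over unchanged.

Step 21
Reactants: 30 (2E)-1-{6-methoxy-2,4-bis(methoxymethoxy)-3-[(2S,4R,6S)-2-{2-[4-(methoxymethoxy)phenyl]ethyl}-6-[4-(methoxymethoxy)phenyl]oxan-4-yl]phenyl}-3-[4-(methoxymethoxy)phenyl]prop-2-en-1-one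
Product: 31 (2E)-1-{2,4-dihydroxy-3-[(2S,4R,6S)-2-[2-(4-hydroxyphenyl)ethyl]-6-(4-hydroxyphenyl)oxan-4-yl]-6-methoxyphenyl}-3-(4-hydroxyphenyl)prop-2-en-1-one
Conditions: 3 M HCl, MeOH/THF, rt to 40 °C, monitored and stopped at full conversion
Reagents that add atoms: none
Why: Acid-catalysed acetal cleavage of five aryl methoxymethyl ethers, the standard release of 2'-hydroxychalcones. The all-equatorial pyran is the thermodynamic isomer, so any reversible ionization at C6 should return the same configuration.

## Compound list

1 | 5-methoxyresorcinol (5-methoxybenzene-1,3-diol) | COc1cc(O)cc(O)c1 | starting material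
2 | 1-methoxy-3,5-bis(methoxymethoxy)benzene | COCOc1cc(OC)cc(OCOC)c1 | intermediate
3 | 4-methoxy-2,6-bis(methoxymethoxy)phenyllithium | [Li]c1c(OCOC)cc(OC)cc1OCOC | intermediate
4 | 4-methoxy-2,6-bis(methoxymethoxy)benzaldehyde | COCOc1cc(OC)cc(OCOC)c1C=O | intermediate
5 | 2,6-dihydroxy-4-methoxybenzaldehyde | COc1cc(O)c(C=O)c(O)c1 | intermediate
6 | 2,6-bis(benzyloxy)-4-methoxybenzaldehyde | COc1cc(OCc2ccccc2)c(C=O)c(OCc2ccccc2)c1 | intermediate
7 | diethyl 2,4-diacetyl-3-[2,6-bis(benzyloxy)-4-methoxyphenyl]pentanedioate (mixture of diastereomers, partly as its cyclic aldol form) | CCOC(=O)C(C(C)=O)C(c1c(OCc2ccccc2)cc(OC)cc1OCc1ccccc1)C(C(C)=O)C(=O)OCC | intermediate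
8 | 3-[2,6-bis(benzyloxy)-4-methoxyphenyl]pentanedioic acid | COc1cc(OCc2ccccc2)c(C(CC(=O)O)CC(=O)O)c(OCc2ccccc2)c1 | intermediate
9 | 4-[2,6-bis(benzyloxy)-4-methoxyphenyl]oxane-2,6-dione | COc1cc(OCc2ccccc2)c(C2CC(=O)OC(=O)C2)c(OCc2ccccc2)c1 | intermediate
10 | (3R)-3-[2,6-bis(benzyloxy)-4-methoxyphenyl]-5-methoxy-5-oxopentanoic acid | COc1cc(OCc2ccccc2)c([C@@H](CC(=O)OC)CC(=O)O)c(OCc2ccccc2)c1 | intermediate
11 | (3S)-3-[2,6-bis(benzyloxy)-4-methoxyphenyl]-5-[methoxy(methyl)amino]-5-oxopentanoic acid | COc1cc(OCc2ccccc2)c([C@@H](CC(=O)N(C)OC)CC(=O)O)c(OCc2ccccc2)c1 | intermediate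
12 | 1-(benzyloxy)-4-bromobenzene | Brc1ccc(OCc2ccccc2)cc1 | starting material
13 | 4-(benzyloxy)phenylmagnesium bromide | Br[Mg]c1ccc(OCc2ccccc2)cc1 | intermediate
14 | (3S)-3-[2,6-bis(benzyloxy)-4-methoxyphenyl]-5-[4-(benzyloxy)phenyl]-5-oxopentanoic acid | COc1cc(OCc2ccccc2)c([C@@H](CC(=O)c2ccc(OCc3ccccc3)cc2)CC(=O)O)c(OCc2ccccc2)c1 | intermediate
15 | S-ethyl (3S)-3-[2,6-bis(benzyloxy)-4-methoxyphenyl]-5-[4-(benzyloxy)phenyl]-5-oxopentanethioate | COc1cc(OCc2ccccc2)c([C@@H](CC(=O)c2ccc(OCc3ccccc3)cc2)CC(=O)SCC)c(OCc2ccccc2)c1 | intermediate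
16 | tyrosol (4-(2-hydroxyethyl)phenol) | OCCc1ccc(O)cc1 | starting material
17 | 2-[4-(benzyloxy)phenyl]ethanol | OCCc1ccc(OCc2ccccc2)cc1 | intermediate
18 | 1-(benzyloxy)-4-(2-iodoethyl)benzene | ICCc1ccc(OCc2ccccc2)cc1 | intermediate
19 | 2-[4-(benzyloxy)phenyl]ethylzinc iodide | I[Zn]CCc1ccc(OCc2ccccc2)cc1 | intermediate
20 | (3R)-3-[2,6-bis(benzyloxy)-4-methoxyphenyl]-1,7-bis[4-(benzyloxy)phenyl]heptane-1,5-dione | COc1cc(OCc2ccccc2)c([C@@H](CC(=O)c2ccc(OCc3ccccc3)cc2)CC(=O)CCc2ccc(OCc3ccccc3)cc2)c(OCc2ccccc2)c1 | intermediate
21 | 4-[2,6-bis(benzyloxy)-4-methoxyphenyl]-6-[4-(benzyloxy)phenyl]-2-{2-[4-(benzyloxy)phenyl]ethyl}-2-(triethylsilyloxy)oxane, C4 and C6 arranged as in 22, both epimers at C2 | COc1cc(OCc2ccccc2)c([C@@H]2CC(CCc3ccc(OCc4ccccc4)cc3)(O[Si](CC)(CC)CC)O[C@H](c3ccc(OCc4ccccc4)cc3)C2)c(OCc2ccccc2)c1 | intermediate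
22 | (2S,4R,6S)-4-[2,6-bis(benzyloxy)-4-methoxyphenyl]-2-{2-[4-(benzyloxy)phenyl]ethyl}-6-[4-(benzyloxy)phenyl]oxane | COc1cc(OCc2ccccc2)c([C@@H]2C[C@H](CCc3ccc(OCc4ccccc4)cc3)O[C@H](c3ccc(OCc4ccccc4)cc3)C2)c(OCc2ccccc2)c1 | intermediate
23 | 2-[(2S,4R,6S)-2-[2-(4-hydroxyphenyl)ethyl]-6-(4-hydroxyphenyl)oxan-4-yl]-5-methoxybenzene-1,3-diol | COc1cc(O)c([C@@H]2C[C@H](CCc3ccc(O)cc3)O[C@H](c3ccc(O)cc3)C2)c(O)c1 | intermediate
24 | (2S,4R,6S)-4-[4-methoxy-2,6-bis(methoxymethoxy)phenyl]-2-{2-[4-(methoxymethoxy)phenyl]ethyl}-6-[4-(methoxymethoxy)phenyl]oxane | COc1cc(OCOC)c([C@@H]2C[C@H](CCc3ccc(OCOC)cc3)O[C@H](c3ccc(OCOC)cc3)C2)c(OCOC)c1 | intermediate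
25 | (2S,4R,6S)-4-[3-bromo-4-methoxy-2,6-bis(methoxymethoxy)phenyl]-2-{2-[4-(methoxymethoxy)phenyl]ethyl}-6-[4-(methoxymethoxy)phenyl]oxane | COc1cc(OCOC)c([C@@H]2C[C@H](CCc3ccc(OCOC)cc3)O[C@H](c3ccc(OCOC)cc3)C2)c(OCOC)c1Br | intermediate
26 | 4-hydroxybenzaldehyde | O=Cc1ccc(O)cc1 | starting material
27 | 4-(methoxymethoxy)benzaldehyde | COCOc1ccc(C=O)cc1 | intermediate
28 | (2E)-N-methoxy-3-[4-(methoxymethoxy)phenyl]-N-methylprop-2-enamide | COCOc1ccc(/C=C/C(=O)N(C)OC)cc1 | intermediate
29 | ring A aryllithium from 25 (lithium in place of bromine) | COc1cc(OCOC)c([C@@H]2C[C@H](CCc3ccc(OCOC)cc3)O[C@H](c3ccc(OCOC)cc3)C2)c(OCOC)c1[Li] | intermediate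
30 | (2E)-1-{6-methoxy-2,4-bis(methoxymethoxy)-3-[(2S,4R,6S)-2-{2-[4-(methoxymethoxy)phenyl]ethyl}-6-[4-(methoxymethoxy)phenyl]oxan-4-yl]phenyl}-3-[4-(methoxymethoxy)phenyl]prop-2-en-1-one | COc1cc(OCOC)c([C@@H]2C[C@H](CCc3ccc(OCOC)cc3)O[C@H](c3ccc(OCOC)cc3)C2)c(OCOC)c1C(=O)/C=C/c1ccc(OCOC)cc1 | intermediate
31 | (2E)-1-{2,4-dihydroxy-3-[(2S,4R,6S)-2-[2-(4-hydroxyphenyl)ethyl]-6-(4-hydroxyphenyl)oxan-4-yl]-6-methoxyphenyl}-3-(4-hydroxyphenyl)prop-2-en-1-one | COc1cc(O)c([C@@H]2C[C@H](CCc3ccc(O)cc3)O[C@H](c3ccc(O)cc3)C2)c(O)c1C(=O)/C=C/c1ccc(O)cc1 | target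

## Step count and least certain steps

Total step count: 21. Longest linear sequence: 17 steps (steps 1 to 10, 13 to 17, 20 and 21).

Step 14 (key step). The most likely failure is hydride transfer to an open-chain silylated ketone before the ring has closed. C2 would then be set without the ring and with poor diastereoselection, and the aryl ketone could be reduced past the alcohol. A second danger is further ionization and reduction of the benzylic C6–O1 bond. The fallback sets out from 14 and sets the two oxygen-bearing centres one at a time.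
- Asymmetric transfer hydrogenation of the aryl ketone with RuCl(p-cymene)[(S,S)-TsNCH(Ph)CH(Ph)NH2] (divalent ruthenium) in HCO2H/Et3N should give (3S,5S)-3-[2,6-bis(benzyloxy)-4-methoxyphenyl]-5-[4-(benzyloxy)phenyl]-5-hydroxypentanoic acid F1, with C6 set by the catalyst.
- Acid-catalysed lactonization gives the cis lactone (4S,6S)-4-[2,6-bis(benzyloxy)-4-methoxyphenyl]-6-[4-(benzyloxy)phenyl]oxan-2-one F2.
- Addition of 2-[4-(benzyloxy)phenyl]ethylmagnesium iodide F3 (from 18 and Mg) at −78 °C gives the lactol 4-[2,6-bis(benzyloxy)-4-methoxyphenyl]-6-[4-(benzyloxy)phenyl]-2-{2-[4-(benzyloxy)phenyl]ethyl}oxan-2-ol F4.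
- Reduction of F4 with Et3SiH and BF3·OEt2 at −78 °C passes through a single cyclic oxocarbenium ion with two equatorial anchors and, by axial hydride delivery, comes back to the route at 22.

Step 5. The Michael addition of the second acetoacetate to the hindered, electron-rich arylidene intermediate may be sluggish, so the sequence could stall after the Knoevenagel condensation or revert during the alkaline cleavage. The fallback sets out from 6 and replaces conjugate addition by cation chemistry. Treatment with 1-methoxy-1-(trimethylsilyloxy)ethene (3 equiv) and catalytic Me3SiOTf in CH2Cl2 should give a Mukaiyama aldol addition followed by SN1 substitution of the benzylic silyl ether through the planar, trioxygenated benzylic cation. The product is dimethyl 3-[2,6-bis(benzyloxy)-4-methoxyphenyl]pentanedioate F5; saponification with LiOH comes back to the route at 8.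

Step 7. Discrimination between the two enantiotopic carbonyl groups may be insufficient with this bulky, di-ortho-substituted aryl group, which would give a half-ester of low enantiomeric purity. The fallback sets out from 9. Uncatalysed methanolysis gives racemic 3-[2,6-bis(benzyloxy)-4-methoxyphenyl]-5-methoxy-5-oxopentanoic acid F6. This is resolved by crystallization of its 1-phenylethylamine salt F7 (made with the amine enantiomer that furnishes the (3R)-half-ester in the crystals). Acidification of the salt comes back to the route at 10, and the unwanted enantiomer is returned to 8 by saponification.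

Step 20. The hindered aryllithium may be protonated before it is acylated, or it may add in conjugate fashion to the unsaturated amide. The fallback sets out from 25 and builds the enone by condensation. The same exchange to 29 is followed by acylation with N-methoxy-N-methylacetamide to give 1-{6-methoxy-2,4-bis(methoxymethoxy)-3-[(2S,4R,6S)-2-{2-[4-(methoxymethoxy)phenyl]ethyl}-6-[4-(methoxymethoxy)phenyl]oxan-4-yl]phenyl}ethanone F8. Claisen–Schmidt condensation of F8 with 27 (KOH, EtOH, rt) comes back to the route at 30.

Step 21. Removal of five acetals by acid may be accompanied by ionization of the C6–O1 benzylic bond (epimerization or solvolytic ring opening) and by cyclization of the 2'-hydroxychalcone to the flavanone. The fallback sets out from 23 and uses allyl ethers, which leave under neutral conditions.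
- Allyl bromide and K2CO3 in DMF give (2S,4R,6S)-4-[4-methoxy-2,6-bis(allyloxy)phenyl]-2-{2-[4-(allyloxy)phenyl]ethyl}-6-[4-(allyloxy)phenyl]oxane F9.
- NBS gives its ring A monobromide F10, and n-BuLi at −78 °C gives the aryllithium F11.
- F11 is acylated with (2E)-N-methoxy-N-methyl-3-[4-(allyloxy)phenyl]prop-2-enamide F12, made from commercial 4-(allyloxy)benzaldehyde as in step 19, to give the penta-O-allyl chalcone F13.
- Pd(PPh3)4 (zerovalent palladium) with morpholine in THF at rt removes the allyl groups and comes back to the route at 31.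

## Further compounds

F1 | step 14 | (3S,5S)-3-[2,6-bis(benzyloxy)-4-methoxyphenyl]-5-[4-(benzyloxy)phenyl]-5-hydroxypentanoic acid | COc1cc(OCc2ccccc2)c([C@@H](C[C@H](O)c2ccc(OCc3ccccc3)cc2)CC(=O)O)c(OCc2ccccc2)c1
F2 | step 14 | (4S,6S)-4-[2,6-bis(benzyloxy)-4-methoxyphenyl]-6-[4-(benzyloxy)phenyl]oxan-2-one | COc1cc(OCc2ccccc2)c([C@@H]2CC(=O)O[C@H](c3ccc(OCc4ccccc4)cc3)C2)c(OCc2ccccc2)c1
F3 | step 14 | 2-[4-(benzyloxy)phenyl]ethylmagnesium iodide | I[Mg]CCc1ccc(OCc2ccccc2)cc1
F4 | step 14 | 4-[2,6-bis(benzyloxy)-4-methoxyphenyl]-6-[4-(benzyloxy)phenyl]-2-{2-[4-(benzyloxy)phenyl]ethyl}oxan-2-ol (C4 and C6 as in 22, anomeric mixture) | COc1cc(OCc2ccccc2)c([C@@H]2CC(O)(CCc3ccc(OCc4ccccc4)cc3)O[C@H](c3ccc(OCc4ccccc4)cc3)C2)c(OCc2ccccc2)c1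
F5 | step 5 | dimethyl 3-[2,6-bis(benzyloxy)-4-methoxyphenyl]pentanedioate | COC(=O)CC(CC(=O)OC)c1c(OCc2ccccc2)cc(OC)cc1OCc1ccccc1
F6 | step 7 | racemic 3-[2,6-bis(benzyloxy)-4-methoxyphenyl]-5-methoxy-5-oxopentanoic acid | COc1cc(OCc2ccccc2)c(C(CC(=O)OC)CC(=O)O)c(OCc2ccccc2)c1
F7 | step 7 | 1-phenylethylammonium salt of (3R)-3-[2,6-bis(benzyloxy)-4-methoxyphenyl]-5-methoxy-5-oxopentanoic acid (one enantiomer of the amine, its configuration not encoded in the SMILES) | COc1cc(OCc2ccccc2)c([C@@H](CC(=O)OC)CC(=O)O)c(OCc2ccccc2)c1.CC(N)c1ccccc1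
F8 | step 20 | 1-{6-methoxy-2,4-bis(methoxymethoxy)-3-[(2S,4R,6S)-2-{2-[4-(methoxymethoxy)phenyl]ethyl}-6-[4-(methoxymethoxy)phenyl]oxan-4-yl]phenyl}ethanone | COc1cc(OCOC)c([C@@H]2C[C@H](CCc3ccc(OCOC)cc3)O[C@H](c3ccc(OCOC)cc3)C2)c(OCOC)c1C(C)=O
F9 | step 21 | (2S,4R,6S)-4-[4-methoxy-2,6-bis(allyloxy)phenyl]-2-{2-[4-(allyloxy)phenyl]ethyl}-6-[4-(allyloxy)phenyl]oxane | COc1cc(OCC=C)c([C@@H]2C[C@H](CCc3ccc(OCC=C)cc3)O[C@H](c3ccc(OCC=C)cc3)C2)c(OCC=C)c1
F10 | step 21 | (2S,4R,6S)-4-[3-bromo-4-methoxy-2,6-bis(allyloxy)phenyl]-2-{2-[4-(allyloxy)phenyl]ethyl}-6-[4-(allyloxy)phenyl]oxane | COc1cc(OCC=C)c([C@@H]2C[C@H](CCc3ccc(OCC=C)cc3)O[C@H](c3ccc(OCC=C)cc3)C2)c(OCC=C)c1Br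
F11 | step 21 | ring A aryllithium from F10 (lithium in place of bromine) | COc1cc(OCC=C)c([C@@H]2C[C@H](CCc3ccc(OCC=C)cc3)O[C@H](c3ccc(OCC=C)cc3)C2)c(OCC=C)c1[Li]
F12 | step 21 | (2E)-N-methoxy-N-methyl-3-[4-(allyloxy)phenyl]prop-2-enamide | C=CCOc1ccc(/C=C/C(=O)N(C)OC)cc1
F13 | step 21 | (2E)-1-{6-methoxy-2,4-bis(allyloxy)-3-[(2S,4R,6S)-2-{2-[4-(allyloxy)phenyl]ethyl}-6-[4-(allyloxy)phenyl]oxan-4-yl]phenyl}-3-[4-(allyloxy)phenyl]prop-2-en-1-one | COc1cc(OCC=C)c([C@@H]2C[C@H](CCc3ccc(OCC=C)cc3)O[C@H](c3ccc(OCC=C)cc3)C2)c(OCC=C)c1C(=O)/C=C/c1ccc(OCC=C)cc1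
A1 | alternative 1 | (1S)-1-[4-(benzyloxy)phenyl]-2-{2-[(2S)-4-[4-(benzyloxy)phenyl]-2-(tert-butyldimethylsilyloxy)butyl]-1,3-dithian-2-yl}ethanol | O[C@H](c1ccc(OCc2ccccc2)cc1)CC1(C[C@@H](O[Si](C)(C)C(C)(C)C)CCc2ccc(OCc3ccccc3)cc2)SCCCS1
A2 | alternative 1 | 2-(tert-butyldimethylsilyl)-1,3-dithiane | CC(C)(C)[Si](C)(C)C1SCCCS1
A3 | alternative 1 | (2S)-2-{2-[4-(benzyloxy)phenyl]ethyl}oxirane | C1[C@H](CCc2ccc(OCc3ccccc3)cc2)O1
A4 | alternative 1 | (2R)-2-[4-(benzyloxy)phenyl]oxirane | C1[C@@H](c2ccc(OCc3ccccc3)cc2)O1
A5 | alternative 2 | (2R,6S)-6-[4-(benzyloxy)phenyl]-4-[4-methoxy-2,6-bis(methoxymethoxy)phenyl]-3,6-dihydro-2H-pyran-2-carboxylic acid | COc1cc(OCOC)c(C2=C[C@@H](c3ccc(OCc4ccccc4)cc3)O[C@@H](C(=O)O)C2)c(OCOC)c1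
A6 | alternative 2 | (5R,6R)-5-[4-(benzyloxy)phenyl]-6-{1-[4-methoxy-2,6-bis(methoxymethoxy)phenyl]ethenyl}-1,4-dioxan-2-one (trans) | O=C1CO[C@H](c2ccc(OCc3ccccc3)cc2)[C@@H](C(=C)c2c(OCOC)cc(OC)cc2OCOC)O1
A7 | alternative 3 | 4-[(2S,6S)-6-{2-[4-(benzyloxy)phenyl]ethyl}-4-(triethylsilyloxy)-3,6-dihydro-2H-pyran-2-yl]phenyl 2,2-dimethylpropanoate | CC[Si](CC)(CC)OC1=C[C@H](CCc2ccc(OCc3ccccc3)cc2)O[C@H](c2ccc(OC(=O)C(C)(C)C)cc2)C1
A8 | alternative 3 | triethyl{[(3E)-6-[4-(benzyloxy)phenyl]hexa-1,3-dien-2-yl]oxy}silane | C=C(O[Si](CC)(CC)CC)/C=C/CCc1ccc(OCc2ccccc2)cc1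
A9 | alternative 3 | 4-formylphenyl 2,2-dimethylpropanoate | CC(C)(C)C(=O)Oc1ccc(C=O)cc1
A10 | alternative 3 | chloro{2-(1-adamantyl)-4-methyl-6-[({(1S,2R)-2-oxidoindan-1-yl}imino)methyl]phenolato}chromium (trivalent chromium) | Cc1cc(C=N[C@H]2c3ccccc3C[C@H]2[O-])c([O-])c(c1)C12CC3CC(CC(C3)C1)C2.[Cr+3].[Cl-]
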